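**Retrosynthetic overview**

1. Ring A is the 7-methoxyindole (atoms N1–C7a) and ring B the N-linked indole (primed atoms). The two indole β-bromines (C3–Br, C3'–Br) are put on last, after removal of an N1 tosyl group.
2. The plan rests on N1' of ring B, a nitrogen bound to three carbons: C4 of ring A, C2' and C7a'. Cutting N1'–C2' and N1'–C7a' leaves a primary amine on C4 of ring A and an ortho-iodoarylacetaldehyde whose bromine (the later C5'–Br) is already para to iodine.
3. The ring A amine comes from 4-bromo-7-methoxyindole: N-tosylation, Pd amination at C4, then NBS bromination at C5 ortho to the new NH2. The indole itself comes from a Bartoli reaction of 4-bromo-2-nitroanisole.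
4. The aldehyde comes from 5-bromo-2-iodobenzaldehyde by methoxymethylene Wittig homologation and enol ether hydrolysis.
5. Ring order: pyrrole ring of ring A (step 1), then pyrrole ring of ring B (step 7). Both benzene rings are bought.

Key step: step 7

Remark on the chemistry: the target structure has no stereocentre and no stereo descriptor; possible hindered rotation about the C4–N1' bond is left unassigned and the material is taken as the racemate.

**Route**

Step 1
Reactants: 1 4-bromo-2-nitroanisole; 2 vinylmagnesium bromide
Product: 3 4-bromo-7-methoxy-1H-indole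
Conditions: 2 (3.2 equiv), THF, −40 °C; then aq. NH4Cl
Reagents that add atoms: vinylmagnesium bromide (compound 2), C=C[Mg]Br
Why: Bartoli indole synthesis, in which the nitroarene is converted through the nitrosoarene into an N-aryl-O-vinylhydroxylamine whose [3,3]-sigmatropic shift goes to the only free ortho carbon, so the methoxy group ends at C7 and the bromine at C4.

Step 2
Reactants: 3 4-bromo-7-methoxy-1H-indole
Product: 4 4-bromo-7-methoxy-1-tosylindole
Conditions: NaH, THF, 0 °C; TsCl, 0 °C → rt
Reagents that add atoms: p-toluenesulfonyl chloride, Cc1ccc(cc1)S(=O)(=O)Cl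
Why: N-sulfonylation of the sodium indolide, which masks N1–H for the later base- and metal-mediated steps and deactivates C3 of ring A toward NBS in step 4.

Step 3
Reactants: 4 4-bromo-7-methoxy-1-tosylindole
Product: 6 7-methoxy-1-tosylindol-4-amine, via N-aryl benzophenone ketimine 5 (not isolated)
Conditions: Ph2C=NH, Pd2(dba)3, rac-BINAP, Cs2CO3, PhMe, 100 °C; then 2 M aq. HCl (cat.), THF, rt
Reagents that add atoms: benzophenone imine, N=C(c1ccccc1)c1ccccc1
Why: Buchwald–Hartwig amination with benzophenone imine as ammonia surrogate (zerovalent palladium inserts into C4–Br, the only carbon–halogen bond present, and the weak base Cs2CO3 spares the N-tosyl group), followed by acid-catalysed hydrolysis of the ketimine to the primary amine.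

Step 4
Reactants: 6 7-methoxy-1-tosylindol-4-amine
Product: 7 5-bromo-7-methoxy-1-tosylindol-4-amine
Conditions: NBS (1.0 equiv), DMF, −20 → 0 °C
Reagents that add atoms: N-bromosuccinimide, O=C1CCC(=O)N1Br
Why: Electrophilic aromatic bromination directed by the free NH2, whose para position C7 carries the methoxy group and whose only free ortho carbon is C5, while the N-tosyl group keeps C3 unreactive, so one equivalent at low temperature should brominate C5 only.

Step 5
Reactants: 8 5-bromo-2-iodobenzaldehyde; 9 (methoxymethyl)triphenylphosphonium chloride
Product: 10 4-bromo-1-iodo-2-(2-methoxyethenyl)benzene (E/Z mixture)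
Conditions: 9, KOtBu, THF, 0 °C; then 8, 0 °C → rt
Reagents that add atoms: (methoxymethyl)triphenylphosphonium chloride (compound 9), COC[P+](c1ccccc1)(c1ccccc1)c1ccccc1.[Cl-]
Why: Wittig olefination with the non-stabilised methoxymethylene ylide adds the one carbon needed, the aryl iodide and bromide are inert to the ylide at 0 °C, and the E/Z ratio is irrelevant because both isomers hydrolyse to the same aldehyde.

Step 6
Reactants: 10 4-bromo-1-iodo-2-(2-methoxyethenyl)benzene
Product: 11 2-(5-bromo-2-iodophenyl)acetaldehyde
Conditions: 2 M aq. HCl, THF, 60 °C; used crude at once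
Reagents that add atoms: water, O
Why: Acid-catalysed enol ether hydrolysis (C-protonation to the oxocarbenium ion, addition of water, loss of methanol) should give the homologated aldehyde, which is carried forward without storage because arylacetaldehydes self-condense.

Step 7
Reactants: 7 5-bromo-7-methoxy-1-tosylindol-4-amine; 11 2-(5-bromo-2-iodophenyl)acetaldehyde
Product: 13 5-bromo-4-(5-bromoindol-1-yl)-7-methoxy-1-tosylindole, via Z-enamine 12 (not isolated)
Conditions: 11 (1.5 equiv, slow addition), 4 Å MS, PhMe, rt → 50 °C; then CuI (10 mol %), 1,10-phenanthroline (20 mol %), K3PO4, 100 °C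
Reagents that add atoms: none
Why: Amine 7 condenses with aldehyde 11 to the imine, which tautomerises to the styrene-conjugated secondary enamine 12; its E and Z forms interconvert through the imine, so the Z isomer that places nitrogen next to the C–I bond is continuously supplied. K3PO4 deprotonates the enamine N–H on monovalent copper, the adjacent C–I bond adds oxidatively to give a six-membered trivalent-copper metallacycle, and reductive elimination forms N1'–C7a'. The closest known reaction type is the copper-catalysed condensation and intramolecular Ullmann–Goldberg N-arylation of ortho-haloaryl aldehydes or ketones with primary amines, which gives N-substituted indoles. The single ring closed, the pyrrole ring of ring B, forms by C(aryl)–N bond formation in a formal 5-exo-trig attack of nitrogen on the iodide carbon and is aromatic as soon as it closes; no stereocentre is formed. The step needs chemoselectivity among one C–I and three C–Br bonds: copper inserts into the iodide far faster than into a bromide, and only the iodide sits where a five-membered ring can form, whereas the bromides could react only intermolecularly. The hindered C4 nitrogen (between C5–Br and the peri C3–H) never has to enter an intermolecular arylation, since its first bond comes from a carbonyl condensation and its second from a ring closure.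

Step 8
Reactants: 13 5-bromo-4-(5-bromoindol-1-yl)-7-methoxy-1-tosylindole
Product: 14 5-bromo-4-(5-bromoindol-1-yl)-7-methoxy-1H-indole
Conditions: KOH, MeOH/THF, 65 °C
Reagents that add atoms: none
Why: Base-mediated N-desulfonylation, in which hydroxide or methoxide attacks sulfur and the indolide anion leaves, while the unactivated aryl bromides, the methyl ether and the N-aryl indole are inert to KOH at this temperature.

Step 9
Reactants: 14 5-bromo-4-(5-bromoindol-1-yl)-7-methoxy-1H-indole
Product: 15 Rivularin B, 3,5-dibromo-4-(3,5-dibromoindol-1-yl)-7-methoxy-1H-indole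
Conditions: NBS (2.05 equiv), DMF, −20 → 0 °C, dark
Reagents that add atoms: N-bromosuccinimide, O=C1CCC(=O)N1Br
Why: Electrophilic aromatic substitution with NBS at the β-carbon of each indole (C3 of ring A and C3' of ring B), the most nucleophilic carbon of each ring system, so two equivalents at low temperature should give the 3,3'-dibromide before C2, C2' or C6 react.

**Compound list**

1 | 4-bromo-2-nitroanisole | COc1ccc(Br)cc1[N+](=O)[O-] | starting material
2 | vinylmagnesium bromide | C=C[Mg]Br | starting material
3 | 4-bromo-7-methoxy-1H-indole | COc1ccc(Br)c2cc[nH]c12 | intermediate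
4 | 4-bromo-7-methoxy-1-tosylindole | Cc1ccc(cc1)S(=O)(=O)n1ccc2c(Br)ccc(OC)c21 | intermediate
5 | N-(diphenylmethylidene)-7-methoxy-1-tosylindol-4-amine (not isolated) | Cc1ccc(cc1)S(=O)(=O)n1ccc2c(N=C(c3ccccc3)c3ccccc3)ccc(OC)c21 | intermediate
6 | 7-methoxy-1-tosylindol-4-amine | Cc1ccc(cc1)S(=O)(=O)n1ccc2c(N)ccc(OC)c21 | intermediate
7 | 5-bromo-7-methoxy-1-tosylindol-4-amine | Cc1ccc(cc1)S(=O)(=O)n1ccc2c(N)c(Br)cc(OC)c21 | intermediate
8 | 5-bromo-2-iodobenzaldehyde | O=Cc1cc(Br)ccc1I | starting material
9 | (methoxymethyl)triphenylphosphonium chloride | COC[P+](c1ccccc1)(c1ccccc1)c1ccccc1.[Cl-] | starting material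
10 | 4-bromo-1-iodo-2-(2-methoxyethenyl)benzene (E/Z mixture) | COC=Cc1cc(Br)ccc1I | intermediate
11 | 2-(5-bromo-2-iodophenyl)acetaldehyde | O=CCc1cc(Br)ccc1I | intermediate
12 | (Z)-5-bromo-N-[2-(5-bromo-2-iodophenyl)ethenyl]-7-methoxy-1-tosylindol-4-amine (not isolated; equilibrates with the E isomer and the imine) | Cc1ccc(cc1)S(=O)(=O)n1ccc2c(N/C=C\c3cc(Br)ccc3I)c(Br)cc(OC)c21 | intermediate
13 | 5-bromo-4-(5-bromoindol-1-yl)-7-methoxy-1-tosylindole | Cc1ccc(cc1)S(=O)(=O)n1ccc2c(-n3ccc4cc(Br)ccc43)c(Br)cc(OC)c21 | intermediate
14 | 5-bromo-4-(5-bromoindol-1-yl)-7-methoxy-1H-indole | COc1cc(Br)c(-n2ccc3cc(Br)ccc32)c2cc[nH]c12 | intermediate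
15 | Rivularin B, 3,5-dibromo-4-(3,5-dibromoindol-1-yl)-7-methoxy-1H-indole | COc1cc(Br)c(-n2cc(Br)c3cc(Br)ccc32)c2c(Br)c[nH]c12 | target

**Step count**

Total steps: 9. Longest linear sequence: 7 steps (steps 1, 2, 3, 4, 7, 8, 9); the aldehyde branch (steps 5 and 6) joins at step 7.

**Steps most likely to fail**

Step 7. The condensation of the hindered, weakly nucleophilic C4 amine may be slower than aldol self-condensation of the enolisable aldehyde, or the enamine may decompose before copper closes the ring. The fallback sets out from 7 and 11 and comes back at 13. Reductive amination (NaBH(OAc)3, AcOH, 1,2-dichloroethane, rt) traps the iminium ion irreversibly as the stable secondary amine N-[2-(5-bromo-2-iodophenyl)ethyl]-5-bromo-7-methoxy-1-tosylindol-4-amine F1. Intramolecular Ullmann amination of the aryl iodide (CuI, K3PO4, DMSO, 90 °C) then closes the five-membered ring as the N-aryl indoline 5-bromo-4-(5-bromoindolin-1-yl)-7-methoxy-1-tosylindole F2. Dehydrogenation with DDQ in toluene aromatises it to 13. The same two bonds from N1' are formed; only the oxidation level of C2'–C3' is adjusted afterwards.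

Step 9. Two indole β-positions must be brominated at once on a free N–H indole, so site control may be lost through over-bromination, and the acid- and light-sensitive 3-bromo-1H-indole may decompose under prolonged exposure to the reagent. The fallback sets out from 13 and comes back at 15, with one reactive site per operation. One equivalent of NBS on 13 brominates only C3' of ring B, because the N-tosyl group deactivates C3 of ring A, and gives 5-bromo-4-(3,5-dibromoindol-1-yl)-7-methoxy-1-tosylindole F3. KOH in MeOH/THF removes the tosyl group to give 5-bromo-4-(3,5-dibromoindol-1-yl)-7-methoxy-1H-indole F4. A single equivalent of NBS at −40 °C then brominates C3 of ring A to give 15.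

Step 6. The arylacetaldehyde may undergo acid-promoted aldol condensation and air oxidation during the hot aqueous hydrolysis and on isolation, so that impure aldehyde enters the key step. The fallback sets out from 10 and comes back at enamine 12, and through it at 13, without ever freeing the aldehyde. Methanol and catalytic TsOH add across the enol ether to give the storable acetal 4-bromo-2-(2,2-dimethoxyethyl)-1-iodobenzene F5. Heating F5 with amine 7 and catalytic TsOH in toluene, with removal of methanol, exchanges the acetal for the enamine 12, which is cyclised with CuI, 1,10-phenanthroline and K3PO4 as in step 7.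

**Further compounds**

F1 | step 7 | N-[2-(5-bromo-2-iodophenyl)ethyl]-5-bromo-7-methoxy-1-tosylindol-4-amine | Cc1ccc(cc1)S(=O)(=O)n1ccc2c(NCCc3cc(Br)ccc3I)c(Br)cc(OC)c21
F2 | step 7 | 5-bromo-4-(5-bromoindolin-1-yl)-7-methoxy-1-tosylindole | Cc1ccc(cc1)S(=O)(=O)n1ccc2c(N3CCc4cc(Br)ccc43)c(Br)cc(OC)c21
F3 | step 9 | 5-bromo-4-(3,5-dibromoindol-1-yl)-7-methoxy-1-tosylindole | Cc1ccc(cc1)S(=O)(=O)n1ccc2c(-n3cc(Br)c4cc(Br)ccc43)c(Br)cc(OC)c21
F4 | step 9 | 5-bromo-4-(3,5-dibromoindol-1-yl)-7-methoxy-1H-indole | COc1cc(Br)c(-n2cc(Br)c3cc(Br)ccc32)c2cc[nH]c12
F5 | step 6 | 4-bromo-2-(2,2-dimethoxyethyl)-1-iodobenzene | COC(OC)Cc1cc(Br)ccc1I
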